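**Strategy**

Everything rests on cutting the bond between C2 and ring A. In the target, ring A (3-bromo-5-hydroxy-4-methoxyphenyl) sits on C2, one atom away from the ester carbon C1, the signature of an aryl group that has moved from a carbonyl carbon to its alpha carbon. One oxidative 1,2-aryl shift, run with a chiral lactate-based trivalent iodine reagent in acidic methanol/trimethyl orthoformate, forms the C2–ring A bond, turns the ketone carbon into the methyl ester and sets C2. The precursor is the tri-O-benzyl dihydrochalcone 13, in which ring A is the ketone aryl group and the chain ends in ring B (2,3-dibromo-4,5-dihydroxyphenyl, as its dibenzyl ether).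

Key step: step 10

Assumption: the (R,R)-reagent dimethyl (2R,2'R)-2,2'-{[2-(diacetoxyiodo)-1,3-phenylene]bis(oxy)}dipropanoate, COC(=O)[C@@H](C)Oc1cccc(O[C@H](C)C(=O)OC)c1I(OC(C)=O)OC(C)=O, is taken to deliver the (R)-ester; if a test run shows the opposite sense, the mirror-image reagent from methyl (R)-lactate is used in the same way.

Remark on the reagent: it is a known compound, made in two operations from 2-iodoresorcinol and methyl (S)-lactate (Mitsunobu etherification with inversion, then NaBO3·4H2O in AcOH), and is treated as a reagent, not as a route compound.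

Remark on structures: C2 of the target is (R) (priorities CO2Me > ring A > CH2–ring B > H). Aldol 11 is racemic and enol ether 15 is expected as a mixture of double-bond isomers, so both are written without stereodescriptors.

**Route**

Step 1
Reactants: 1 apocynin (4-hydroxy-3-methoxyacetophenone)
Product: 2 1-(3-bromo-4-hydroxy-5-methoxyphenyl)ethanone
Conditions: Br2 (1.05 equiv), NaOAc, AcOH, rt
Reagents that add atoms: bromine, BrBr
Why: Electrophilic aromatic bromination: C5, the only free position ortho to the phenol, is by far the most activated carbon, and the acetate buffer keeps HBr from catalysing alpha-bromination of the acetyl group.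

Step 2
Reactants: 2 1-(3-bromo-4-hydroxy-5-methoxyphenyl)ethanone
Product: 3 1-(3-bromo-4,5-dihydroxyphenyl)ethanone
Conditions: AlCl3 (1.2 equiv), pyridine, CH2Cl2, reflux; then cold dilute HCl
Reagents that add atoms: none
Why: AlCl3–pyridine demethylation of an ortho-hydroxy aryl methyl ether: aluminium binds the phenoxide and chelates the neighbouring methoxy oxygen, so chloride removes only that methyl group while ketone and aryl bromide are left alone.

Step 3
Reactants: 3 1-(3-bromo-4,5-dihydroxyphenyl)ethanone
Product: 4 1-(3-bromo-5-hydroxy-4-methoxyphenyl)ethanone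
Conditions: MeI (1.1 equiv), Li2CO3 (1.2 equiv), DMF, 40 °C
Reagents that add atoms: iodomethane, CI
Why: Williamson etherification under acidity control: Li2CO3 ionises only the 4-OH, which is para to the acetyl group and ortho to bromine and hence much more acidic than the 5-OH, so one equivalent of MeI should methylate O4 alone, the behaviour known for 5-bromoprotocatechuic aldehyde.

Step 4
Reactants: 4 1-(3-bromo-5-hydroxy-4-methoxyphenyl)ethanone, 5 benzyl bromide
Product: 6 1-[3-(benzyloxy)-5-bromo-4-methoxyphenyl]ethanone
Conditions: K2CO3, DMF, rt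
Reagents that add atoms: none
Why: Williamson etherification of the remaining phenol with a reactive benzylic halide; the mild carbonate does not enolise the ketone to any useful extent.

Step 5
Reactants: 7 5-bromovanillin (3-bromo-4-hydroxy-5-methoxybenzaldehyde)
Product: 8 2,3-dibromo-4-hydroxy-5-methoxybenzaldehyde
Conditions: Br2 (1.2 equiv), Fe powder (cat.), NaOAc, AcOH, rt → 50 °C
Reagents that add atoms: bromine, BrBr
Why: Electrophilic aromatic bromination with FeBr3 formed in the flask: both positions ortho to the phenol are occupied, so bromine enters C6, para to the methoxy group, which is the documented outcome for 5-bromovanillin and gives the 2,3-dibromo pattern of ring B.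

Step 6
Reactants: 8 2,3-dibromo-4-hydroxy-5-methoxybenzaldehyde
Product: 9 2,3-dibromo-4,5-dihydroxybenzaldehyde
Conditions: AlCl3 (1.2 equiv), pyridine, CH2Cl2, reflux; then cold dilute HCl
Reagents that add atoms: none
Why: The same chelation-directed AlCl3–pyridine demethylation as in step 2, here on a guaiacol-type aldehyde of a class for which it is routine.

Step 7
Reactants: 9 2,3-dibromo-4,5-dihydroxybenzaldehyde, 5 benzyl bromide (2.4 equiv)
Product: 10 4,5-bis(benzyloxy)-2,3-dibromobenzaldehyde
Conditions: K2CO3, DMF, 60 °C
Reagents that add atoms: none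
Why: Double Williamson etherification; both phenoxides of the bromocatechol form readily with K2CO3 and the non-enolisable aldehyde is inert.

Step 8
Reactants: 6 1-[3-(benzyloxy)-5-bromo-4-methoxyphenyl]ethanone, 10 4,5-bis(benzyloxy)-2,3-dibromobenzaldehyde
Product: 12 (2E)-1-[3-(benzyloxy)-5-bromo-4-methoxyphenyl]-3-[4,5-bis(benzyloxy)-2,3-dibromophenyl]prop-2-en-1-one, via aldol adduct 11 (not isolated)
Conditions: NaOH (aq), EtOH/THF, rt
Reagents that add atoms: none
Why: Claisen–Schmidt (crossed aldol) condensation: aldehyde 10 cannot enolise, methyl ketone 6 gives a single enolate, and aldol 11 loses water under the basic conditions to the conjugated E-enone, which should crystallise from the mixture.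

Step 9
Reactants: 12 (2E)-1-[3-(benzyloxy)-5-bromo-4-methoxyphenyl]-3-[4,5-bis(benzyloxy)-2,3-dibromophenyl]prop-2-en-1-one
Product: 13 1-[3-(benzyloxy)-5-bromo-4-methoxyphenyl]-3-[4,5-bis(benzyloxy)-2,3-dibromophenyl]propan-1-one
Conditions: [(Ph3P)CuH]6 (0.3 equiv), degassed H2O, THF/toluene, rt
Reagents that add atoms: none
Why: Conjugate reduction with copper hydride (Stryker reduction): hydride from monovalent copper adds to the beta carbon, the copper enolate is protonated by water, and aryl bromides and benzyl ethers, which rule out catalytic hydrogenation, are inert to the reagent.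

Step 10
Reactants: 13 1-[3-(benzyloxy)-5-bromo-4-methoxyphenyl]-3-[4,5-bis(benzyloxy)-2,3-dibromophenyl]propan-1-one
Product: 17 methyl (2R)-2-[3-(benzyloxy)-5-bromo-4-methoxyphenyl]-3-[4,5-bis(benzyloxy)-2,3-dibromophenyl]propanoate, via dimethyl ketal 14 (not isolated), via methyl enol ether 15 (not isolated), via trimethyl orthoester 16 (not isolated)
Conditions: TsOH·H2O (2 equiv), HC(OMe)3/MeOH/CH2Cl2, rt; then (R,R)-ArI(OAc)2 (1.3 equiv), −30 °C → rt; then H2O
Reagents that add atoms: trimethyl orthoformate, COC(OC)OC; methanol, CO; water, O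
Why: TsOH and HC(OMe)3 ketalise 13 to 14, which loses methanol to the electron-rich enol ether 15; the chiral aryl(tosyloxy)iodane formed from the diacetate and TsOH adds to one face of this double bond and leaves trivalent iodine on C2. Ring A, still on the former carbonyl carbon C1, then bridges to C2 as a phenonium ion and pushes out the iodoarene with inversion, and the resulting dimethoxycarbenium ion is taken up by methanol as orthoester 16, which water converts into ester 17 on work-up. The closest known reaction is the oxidative 1,2-aryl migration of alkyl aryl ketones to methyl 2-arylalkanoates in orthoformate with Tl(NO3)3 or PhI(OAc)2, which lactate-derived iodoarenes render enantioselective. No ring is closed, and the one new stereocentre, C2, is under reagent control: the lactate arms of the iodane choose the face of 15 and the stereospecific, invertive shift hands that choice on to the C–aryl bond. The step needs aryl migration to outrun capture of the alpha-iodanyl ketal by methanol and loss of a C3 hydrogen; ring A is the only group on C1 able to bridge and its 4-methoxy group stabilises the phenonium ion, whereas ring B is insulated by C3 and deactivated by two bromines. The benzyl ethers keep every phenol away from the oxidant, and the low temperature serves the ee.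

Step 11
Reactants: 17 methyl (2R)-2-[3-(benzyloxy)-5-bromo-4-methoxyphenyl]-3-[4,5-bis(benzyloxy)-2,3-dibromophenyl]propanoate
Product: 18 methyl (2R)-2-(3-bromo-5-hydroxy-4-methoxyphenyl)-3-(2,3-dibromo-4,5-dihydroxyphenyl)propanoate
Conditions: BCl3 (6 equiv), pentamethylbenzene (9 equiv), CH2Cl2, −78 °C; then MeOH/CHCl3, aqueous work-up
Reagents that add atoms: none
Why: Lewis-acid debenzylation with a non-basic cation scavenger: BCl3 activates the three aryl benzyl ethers, pentamethylbenzene traps the benzyl cations by Friedel–Crafts alkylation before they can attack the electron-rich rings, and at −78 °C the methyl ether, the methyl ester, the aryl bromides and the C2 stereocentre (not epimerisable under acid) should be spared.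

**Compound list**

1 | apocynin (4-hydroxy-3-methoxyacetophenone) | CC(=O)c1ccc(O)c(OC)c1 | starting material
2 | 1-(3-bromo-4-hydroxy-5-methoxyphenyl)ethanone | CC(=O)c1cc(Br)c(O)c(OC)c1 | intermediate
3 | 1-(3-bromo-4,5-dihydroxyphenyl)ethanone | CC(=O)c1cc(O)c(O)c(Br)c1 | intermediate
4 | 1-(3-bromo-5-hydroxy-4-methoxyphenyl)ethanone | CC(=O)c1cc(O)c(OC)c(Br)c1 | intermediate
5 | benzyl bromide | BrCc1ccccc1 | starting material
6 | 1-[3-(benzyloxy)-5-bromo-4-methoxyphenyl]ethanone | CC(=O)c1cc(OCc2ccccc2)c(OC)c(Br)c1 | intermediate
7 | 5-bromovanillin (3-bromo-4-hydroxy-5-methoxybenzaldehyde) | COc1cc(C=O)cc(Br)c1O | starting material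
8 | 2,3-dibromo-4-hydroxy-5-methoxybenzaldehyde | COc1cc(C=O)c(Br)c(Br)c1O | intermediate
9 | 2,3-dibromo-4,5-dihydroxybenzaldehyde | O=Cc1cc(O)c(O)c(Br)c1Br | intermediate
10 | 4,5-bis(benzyloxy)-2,3-dibromobenzaldehyde | O=Cc1cc(OCc2ccccc2)c(OCc2ccccc2)c(Br)c1Br | intermediate
11 | racemic aldol adduct 1-[3-(benzyloxy)-5-bromo-4-methoxyphenyl]-3-[4,5-bis(benzyloxy)-2,3-dibromophenyl]-3-hydroxypropan-1-one (formed and dehydrated in the flask) | O=C(CC(O)c1cc(OCc2ccccc2)c(OCc2ccccc2)c(Br)c1Br)c1cc(OCc2ccccc2)c(OC)c(Br)c1 | intermediate
12 | (2E)-1-[3-(benzyloxy)-5-bromo-4-methoxyphenyl]-3-[4,5-bis(benzyloxy)-2,3-dibromophenyl]prop-2-en-1-one | O=C(/C=C/c1cc(OCc2ccccc2)c(OCc2ccccc2)c(Br)c1Br)c1cc(OCc2ccccc2)c(OC)c(Br)c1 | intermediate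
13 | 1-[3-(benzyloxy)-5-bromo-4-methoxyphenyl]-3-[4,5-bis(benzyloxy)-2,3-dibromophenyl]propan-1-one | O=C(CCc1cc(OCc2ccccc2)c(OCc2ccccc2)c(Br)c1Br)c1cc(OCc2ccccc2)c(OC)c(Br)c1 | intermediate
14 | dimethyl ketal of 13, 1-(benzyloxy)-5-{3-[4,5-bis(benzyloxy)-2,3-dibromophenyl]-1,1-dimethoxypropyl}-3-bromo-2-methoxybenzene (formed and consumed in the flask) | COC(CCc1cc(OCc2ccccc2)c(OCc2ccccc2)c(Br)c1Br)(OC)c1cc(OCc2ccccc2)c(OC)c(Br)c1 | intermediate
15 | methyl enol ether of 13, 1-(benzyloxy)-5-{3-[4,5-bis(benzyloxy)-2,3-dibromophenyl]-1-methoxyprop-1-en-1-yl}-3-bromo-2-methoxybenzene (mixture of double-bond isomers, formed and consumed in the flask) | COC(=CCc1cc(OCc2ccccc2)c(OCc2ccccc2)c(Br)c1Br)c1cc(OCc2ccccc2)c(OC)c(Br)c1 | intermediate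
16 | (2R)-2-[3-(benzyloxy)-5-bromo-4-methoxyphenyl]-3-[4,5-bis(benzyloxy)-2,3-dibromophenyl]-1,1,1-trimethoxypropane (orthoester, hydrolysed on work-up) | COC(OC)(OC)[C@H](Cc1cc(OCc2ccccc2)c(OCc2ccccc2)c(Br)c1Br)c1cc(OCc2ccccc2)c(OC)c(Br)c1 | intermediate
17 | methyl (2R)-2-[3-(benzyloxy)-5-bromo-4-methoxyphenyl]-3-[4,5-bis(benzyloxy)-2,3-dibromophenyl]propanoate | COC(=O)[C@H](Cc1cc(OCc2ccccc2)c(OCc2ccccc2)c(Br)c1Br)c1cc(OCc2ccccc2)c(OC)c(Br)c1 | intermediate
18 | methyl (2R)-2-(3-bromo-5-hydroxy-4-methoxyphenyl)-3-(2,3-dibromo-4,5-dihydroxyphenyl)propanoate | COC(=O)[C@H](Cc1cc(O)c(O)c(Br)c1Br)c1cc(O)c(OC)c(Br)c1 | target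

**Step count and risks**

Total step count: 11. Longest linear sequence: 8 steps (steps 1, 2, 3, 4, 8, 9, 10 and 11, from apocynin).

Steps most likely to fail:

1. Step 10 (key step). Two things may go wrong. The iodane may discriminate poorly between the faces of the enol ether, so that the ester forms with low ee. Or ring A may bridge too slowly, because its 4-methoxy group is twisted out of conjugation by the flanking bromine and benzyloxy group, so that methanol captures the alpha-iodanyl ketal (alpha-methoxylation) instead. The fallback replaces reagent control by auxiliary control and runs from 13 back to 17. Ketone 13 is ketalised with dimethyl (2S,3S)-tartrate (HC(OMe)3, MsOH cat., 90 °C) to dimethyl (4S,5S)-2-[3-(benzyloxy)-5-bromo-4-methoxyphenyl]-2-{2-[4,5-bis(benzyloxy)-2,3-dibromophenyl]ethyl}-1,3-dioxolane-4,5-dicarboxylate F1. Alpha-bromination with PhNMe3Br3 in THF at 0 °C, a reagent mild enough to leave the alkoxyarenes alone, proceeds through the ring-opened enol ether and should be steered by the tartrate to dimethyl (4S,5S)-2-[3-(benzyloxy)-5-bromo-4-methoxyphenyl]-2-{(1R)-2-[4,5-bis(benzyloxy)-2,3-dibromophenyl]-1-bromoethyl}-1,3-dioxolane-4,5-dicarboxylate F2, which can be enriched by crystallisation. AgBF4 in wet 1,2-dichloroethane then ionises the C–Br bond while ring A shifts with inversion, and water opens the dioxolanylium ion to dimethyl (2S,3S)-2-hydroxy-3-{[(2R)-2-[3-(benzyloxy)-5-bromo-4-methoxyphenyl]-3-[4,5-bis(benzyloxy)-2,3-dibromophenyl]propanoyl]oxy}butanedioate F3. Acid-catalysed transesterification (H2SO4 cat., MeOH, reflux), which does not epimerise C2, returns 17. The (S,S)-tartrate is chosen because tartrate ketals of alkyl aryl ketones with the (R,R) configuration are established to give the (S)-2-aryl acids, the CIP descriptor being carried over from C–Br to C–aryl.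

2. Step 3. The mono-alkylation may lose regiocontrol, giving methylation at O5 or at both oxygens, and the isomers are hard to separate. The fallback reverses the order of the two alkylations and uses kinetic dianion selectivity in place of acidity control; it runs from 3 back to 6, leaving out 4. Catechol 3 is converted into its dianion (NaH, 2.0 equiv, DMSO, rt) and treated with one equivalent of benzyl bromide 5. The more basic and more nucleophilic 5-phenoxide should react first and give 1-[3-(benzyloxy)-5-bromo-4-hydroxyphenyl]ethanone F4. Methylation of the remaining acidic 4-OH (MeI, K2CO3, DMF) then gives 6.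

3. Step 11. Over-cleavage is the concern: once the neighbouring oxygen of ring A carries boron, the crowded 4-methoxy group may be lost by chelation-assisted demethylation, while the benzyl ethers on the deactivated ring B may lag behind and tempt longer or warmer reaction. The fallback abandons Lewis-acid complexation for Brønsted acidolysis with a soft nucleophile and runs from 17 directly to 18 without a new compound (entry F0). In TFA/thioanisole at rt only ethers that can pass their alkyl group on as a benzylic cation are cleaved, the benzyl groups ending on sulfur, so methyl ether and methyl ester are mechanistically out of reach and C2 is not at risk.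

**Further compounds**

F1 | step 10 | dimethyl (4S,5S)-2-[3-(benzyloxy)-5-bromo-4-methoxyphenyl]-2-{2-[4,5-bis(benzyloxy)-2,3-dibromophenyl]ethyl}-1,3-dioxolane-4,5-dicarboxylate | COC(=O)[C@H]1OC(CCc2cc(OCc3ccccc3)c(OCc3ccccc3)c(Br)c2Br)(c2cc(OCc3ccccc3)c(OC)c(Br)c2)O[C@@H]1C(=O)OC
F2 | step 10 | dimethyl (4S,5S)-2-[3-(benzyloxy)-5-bromo-4-methoxyphenyl]-2-{(1R)-2-[4,5-bis(benzyloxy)-2,3-dibromophenyl]-1-bromoethyl}-1,3-dioxolane-4,5-dicarboxylate | COC(=O)[C@H]1OC([C@H](Br)Cc2cc(OCc3ccccc3)c(OCc3ccccc3)c(Br)c2Br)(c2cc(OCc3ccccc3)c(OC)c(Br)c2)O[C@@H]1C(=O)OC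
F3 | step 10 | dimethyl (2S,3S)-2-hydroxy-3-{[(2R)-2-[3-(benzyloxy)-5-bromo-4-methoxyphenyl]-3-[4,5-bis(benzyloxy)-2,3-dibromophenyl]propanoyl]oxy}butanedioate | COC(=O)[C@@H](O)[C@H](OC(=O)[C@H](Cc1cc(OCc2ccccc2)c(OCc2ccccc2)c(Br)c1Br)c1cc(OCc2ccccc2)c(OC)c(Br)c1)C(=O)OC
F4 | step 3 | 1-[3-(benzyloxy)-5-bromo-4-hydroxyphenyl]ethanone | CC(=O)c1cc(OCc2ccccc2)c(O)c(Br)c1
F0 | step 11 | none | none
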